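**Plan**

- Retrosynthesis (labdane numbering C1–C20): cut C12–C13 (side chain, alkyl–alkenyl coupling), then C5–C10 and C3–C4 (both rings of the decalin, one radical cascade), then C10–C1 and C10–C20 (two lactone enolate alkylations), then C8–C9 (asymmetric 1,4-addition).
- Forward: a δ-lactone carries C9–C12; C8 arrives with the exocyclic methylene and the C4–C7 prenyl chain; C10 is made quaternary and its extra carboxyl carbon serves as a traceless radical precursor; ring B closes first (C5–C10), ring A second (C3–C4); the side chain is joined last.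
- Enabling feature: C10 is an all-carbon quaternary centre, so it can be a tertiary radical; C5 is bonded to the gem-dimethyl carbon C4, so C5=C4 is an isopropylidene terminus that a radical attacks at C5; the acetoxy carbon C2 is 1,3 to C4 and C10 in ring A, so a 2-acetoxyallyl arm on C10 ends the cascade and leaves a C2 radical between the two axial methyls.
- Stereochemistry: C9 from ligand-controlled rhodium catalysis; C10 and C5 relayed from C9 through a chair transition state; C2 by hydrogen-atom delivery anti to C19/C20; 13Z from stereoretentive coupling of a Z-iodide.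

Key step: step 9

Remark: the C10 configuration drawn for compounds 8 to 16 is the one expected from anti alkylation; it is erased in step 9, so it does not affect the outcome.

**Route**

Step 1
Reactants: 1 6-methylhept-5-en-2-one
Product: 2 N'-[(2E)-6-methylhept-5-en-2-ylidene]-2,4,6-tri(propan-2-yl)benzenesulfonohydrazide
Conditions: 2,4,6-tri(propan-2-yl)benzenesulfonohydrazide, MeOH, HCl (cat.), rt
Reagents that add atoms: 2,4,6-tri(propan-2-yl)benzenesulfonohydrazide CC(C)c1cc(C(C)C)c(S(=O)(=O)NN)c(C(C)C)c1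
Why: Acid-catalysed hydrazone condensation of the methyl ketone sets up the Shapiro reaction; the E hydrazone places the sulfonamide syn to the methyl group and no stereocentre is formed.

Step 2
Reactants: 2 N'-[(2E)-6-methylhept-5-en-2-ylidene]-2,4,6-tri(propan-2-yl)benzenesulfonohydrazide
Product: 4 (6-methylhepta-1,5-dien-2-yl)boronic acid, via alkenyllithium 3 (not isolated)
Conditions: n-BuLi (2.2 equiv), TMEDA, hexane/THF, −78 to 0 °C; B(Oi-Pr)3, −78 °C to rt; 1 M HCl work-up
Reagents that add atoms: triisopropyl borate CC(C)OB(OC(C)C)OC(C)C; water O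
Why: Shapiro reaction (deprotonation at N–H and at the syn methyl group, loss of arenesulfinate and N2) should give the 2-lithio-1-alkene regioselectively, and borylation with hydrolysis gives the alkenylboronic acid; no stereocentre is formed.

Step 3
Reactants: 4 (6-methylhepta-1,5-dien-2-yl)boronic acid; 5 5,6-dihydro-2H-pyran-2-one
Product: 6 (4R)-4-(6-methylhepta-1,5-dien-2-yl)oxan-2-one
Conditions: Rh(acac)(C2H4)2 (3 mol%), (R)-BINAP, 4 (2.5 equiv), 1,4-dioxane/H2O 10:1, 100 °C
Reagents that add atoms: none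
Why: Hayashi–Miyaura rhodium-catalysed asymmetric 1,4-addition of an alkenylboronic acid to the unsaturated δ-lactone creates C9 (4R in 6), the face being chosen by the BINAP ligand, whose enantiomer is assigned by analogy with aryl additions to this acceptor.

Step 4
Reactants: 6 (4R)-4-(6-methylhepta-1,5-dien-2-yl)oxan-2-one
Product: 8 (3S,4R)-3-methyl-4-(6-methylhepta-1,5-dien-2-yl)oxan-2-one, via lithium enolate 7 (not isolated)
Conditions: LiN(i-Pr)2, THF, −78 °C; MeI, −78 to −40 °C
Reagents that add atoms: iodomethane CI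
Why: Lactone enolate alkylation (SN2 with MeI) introduces C20 trans to the C9 substituent; this centre (C10) becomes quaternary in step 5 and is erased in step 9.

Step 5
Reactants: 8 (3S,4R)-3-methyl-4-(6-methylhepta-1,5-dien-2-yl)oxan-2-one; 9 (3-bromoprop-1-yn-1-yl)trimethylsilane
Product: 11 (3S,4S)-3-methyl-4-(6-methylhepta-1,5-dien-2-yl)-3-[3-(trimethylsilyl)prop-2-yn-1-yl]oxan-2-one, via lithium enolate 10 (not isolated)
Conditions: LiN(i-Pr)2, THF, −78 °C; DMPU; 9, −78 to 0 °C
Reagents that add atoms: none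
Why: A second lactone enolate alkylation with a reactive propargylic bromide builds the quaternary C10 that carries C20, the C1–C3 arm and the carboxyl carbon that leaves later, the electrophile entering anti to the C9 substituent; the silyl cap suppresses allenyl products.

Step 6
Reactants: 11 (3S,4S)-3-methyl-4-(6-methylhepta-1,5-dien-2-yl)-3-[3-(trimethylsilyl)prop-2-yn-1-yl]oxan-2-one
Product: 14 (2S,3S)-5-[(tert-butyldimethylsilyl)oxy]-2-methyl-3-(6-methylhepta-1,5-dien-2-yl)-2-(prop-2-yn-1-yl)pentanoic acid, via potassium hydroxy carboxylate 12 (not isolated), via bis-silyl ester ether 13 (not isolated)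
Conditions: KOH, MeOH/H2O, 60 °C; concentrate; t-BuMe2SiCl, imidazole, DMF, rt; K2CO3 (cat.), MeOH/THF/H2O, rt; pH 5 buffer
Reagents that add atoms: potassium hydroxide [K+].[OH-]; tert-butyldimethylsilyl chloride CC(C)(C)[Si](C)(C)Cl
Why: Saponification opens the δ-lactone and removes the alkynyl silyl group, exhaustive silylation traps the hydroxy carboxylate before it can relactonise, and mild basic methanolysis cleaves only the labile silyl ester; no stereocentre is touched.

Step 7
Reactants: 14 (2S,3S)-5-[(tert-butyldimethylsilyl)oxy]-2-methyl-3-(6-methylhepta-1,5-dien-2-yl)-2-(prop-2-yn-1-yl)pentanoic acid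
Product: 15 1,3-dioxoisoindolin-2-yl (2S,3S)-5-[(tert-butyldimethylsilyl)oxy]-2-methyl-3-(6-methylhepta-1,5-dien-2-yl)-2-(prop-2-yn-1-yl)pentanoate
Conditions: N-hydroxyphthalimide, N,N'-diisopropylcarbodiimide, DMAP (cat.), CH2Cl2, 0 °C to rt
Reagents that add atoms: N-hydroxyphthalimide O=C1c2ccccc2C(=O)N1O
Why: Carbodiimide (Steglich-type) esterification gives the redox-active N-acyloxyphthalimide from which the tertiary C10 radical is released.

Step 8
Reactants: 15 1,3-dioxoisoindolin-2-yl (2S,3S)-5-[(tert-butyldimethylsilyl)oxy]-2-methyl-3-(6-methylhepta-1,5-dien-2-yl)-2-(prop-2-yn-1-yl)pentanoate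
Product: 16 1,3-dioxoisoindolin-2-yl (2S,3S)-2-[2-(acetyloxy)prop-2-en-1-yl]-5-[(tert-butyldimethylsilyl)oxy]-2-methyl-3-(6-methylhepta-1,5-dien-2-yl)pentanoate
Conditions: [RuCl2(p-cymene)]2 (2 mol%), P(2-furyl)3, Na2CO3 (5 mol%), AcOH (2 equiv), toluene, 60 °C
Reagents that add atoms: acetic acid CC(=O)O
Why: Ruthenium-catalysed Markovnikov hydro-acyloxylation of the terminal alkyne turns the propargyl group into the 2-acetoxyallyl arm, so that C2 already carries its acetate; the activated ester and the other alkenes are expected to be spectators.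

Step 9
Reactants: 16 1,3-dioxoisoindolin-2-yl (2S,3S)-2-[2-(acetyloxy)prop-2-en-1-yl]-5-[(tert-butyldimethylsilyl)oxy]-2-methyl-3-(6-methylhepta-1,5-dien-2-yl)pentanoate
Product: 17 (2R,5S,9S,10S)-2β-acetoxy-12-[(tert-butyldimethylsilyl)oxy]-13,14,15,16-tetranorlabd-8(17)-ene
Conditions: Ru(bpy)3(PF6)2 (1 mol%), Hantzsch ester (1.5 equiv), CH2Cl2 (0.01 M), blue LEDs, rt
Reagents that add atoms: none
Why: Proposed new method: the photoreduced catalyst Ru(bpy)3+ (formed by reductive quenching with the Hantzsch ester) transfers one electron to the N-acyloxyphthalimide, which loses phthalimide anion and CO2 to give the tertiary C10 radical; this adds to C5 of the isopropylidene terminus (6-exo-trig, closes ring B and forms the C5–C10 bond), the tertiary C4 radical so formed adds to the CH2 end (C3) of the enol acetate (6-endo-trig, closes ring A), and the α-acetoxy C2 radical takes a hydrogen atom from the Hantzsch ester. The closest known reaction types are the reductive decarboxylative generation of tertiary radicals from N-acyloxyphthalimides for conjugate additions and the radical bicyclisations of polyenes started by titanocene, manganese or metal-hydride reagents, which run in the opposite direction (from C4 towards C10) and have not been ended on an enol ester. C10 and C5 are set in a chair-like transition state for ring B in which the C9 substituent is equatorial, the larger acetoxyallyl arm on the planar C10 radical lies next to C9–H while the methyl lies next to C8 (giving 10β-CH3), and the C4 terminus is equatorial (giving 5α-H and a trans ring fusion). C2 is set last by hydrogen delivery to the α face, because the β face of the ring A radical is covered by the syn-axial C19 and C20 methyl groups, which leaves the acetate axial (2β). The step needs 6-exo attack at C5 to beat 1,5-hydrogen shift from C6 and premature reduction, and 6-endo closure to beat 5-exo closure at C2; both additions go to the less substituted alkene carbon and give tertiary radicals, the side chain is held back as a saturated C11–C12 stub so that no 5-exo acceptor is within reach of C10, and high dilution with a slow hydrogen donor keeps reduction behind cyclisation.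

Step 10
Reactants: 17 (2R,5S,9S,10S)-2β-acetoxy-12-[(tert-butyldimethylsilyl)oxy]-13,14,15,16-tetranorlabd-8(17)-ene
Product: 18 (2R,5S,9S,10S)-2β-acetoxy-13,14,15,16-tetranorlabd-8(17)-en-12-ol
Conditions: HF·pyridine, pyridine/THF, 0 °C to rt
Reagents that add atoms: none
Why: Fluoride-mediated desilylation of the primary silyl ether; the hindered axial acetate and the exocyclic alkene should be stable to buffered HF.

Step 11
Reactants: 18 (2R,5S,9S,10S)-2β-acetoxy-13,14,15,16-tetranorlabd-8(17)-en-12-ol
Product: 19 (2R,5S,9S,10S)-2β-acetoxy-12-iodo-13,14,15,16-tetranorlabd-8(17)-ene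
Conditions: I2, PPh3, imidazole, CH2Cl2, 0 °C
Reagents that add atoms: iodine II
Why: Appel-type iodination of the unhindered primary alcohol by SN2 displacement of the oxyphosphonium group.

Step 12
Reactants: 20 but-2-ynoic acid
Product: 21 (2Z)-3-iodobut-2-enoic acid
Conditions: NaI, AcOH, 110 °C
Reagents that add atoms: sodium iodide [Na+].[I-]
Why: anti-Hydroiodination of the ynoic acid (conjugate addition of iodide, then protonation) gives the Z-β-iodo acid with iodine cis to the carboxyl group.

Step 13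
Reactants: 21 (2Z)-3-iodobut-2-enoic acid
Product: 22 2-(trimethylsilyl)ethyl (2Z)-3-iodobut-2-enoate
Conditions: 2-(trimethylsilyl)ethanol, N,N'-dicyclohexylcarbodiimide, DMAP (cat.), CH2Cl2, 0 °C to rt
Reagents that add atoms: 2-(trimethylsilyl)ethanol C[Si](C)(C)CCO
Why: Steglich esterification installs a fluoride-labile ester, so that the acid can be freed at the end without touching the C2 acetate.

Step 14
Reactants: 19 (2R,5S,9S,10S)-2β-acetoxy-12-iodo-13,14,15,16-tetranorlabd-8(17)-ene; 22 2-(trimethylsilyl)ethyl (2Z)-3-iodobut-2-enoate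
Product: 24 2-(trimethylsilyl)ethyl (2R,5S,9S,10S)-2β-acetoxylabda-8(17),13Z-dien-15-oate, via alkylzinc iodide 23 (not isolated)
Conditions: Zn dust (activated), LiCl, THF, 35 °C; then 22, PdCl2(dppf) (5 mol%), THF/DMA, rt
Reagents that add atoms: none
Why: Negishi coupling: zinc insertion into the primary iodide tolerates the acetate, and the palladium-catalysed coupling with the alkenyl iodide goes with retention, which fixes the 13Z geometry.

Step 15
Reactants: 24 2-(trimethylsilyl)ethyl (2R,5S,9S,10S)-2β-acetoxylabda-8(17),13Z-dien-15-oate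
Product: 25 (2R,5S,9S,10S)-2β-acetoxylabda-8(17),13Z-dien-15-oic acid
Conditions: Bu4NF, THF, 0 °C to rt; 0.5 M HCl work-up
Reagents that add atoms: none
Why: Fluoride attacks silicon and the ester fragments to ethene and the carboxylate (β-elimination), which should leave the acetate, the exocyclic alkene and the Z-enoate untouched.

**Compound list**

1 | 6-methylhept-5-en-2-one | CC(=O)CCC=C(C)C | starting material
2 | N'-[(2E)-6-methylhept-5-en-2-ylidene]-2,4,6-tri(propan-2-yl)benzenesulfonohydrazide | CC(C)=CCC/C(C)=N/NS(=O)(=O)c1c(C(C)C)cc(C(C)C)cc1C(C)C | intermediate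
3 | (6-methylhepta-1,5-dien-2-yl)lithium | [Li]C(=C)CCC=C(C)C | intermediate
4 | (6-methylhepta-1,5-dien-2-yl)boronic acid | OB(O)C(=C)CCC=C(C)C | intermediate
5 | 5,6-dihydro-2H-pyran-2-one | O=C1C=CCCO1 | starting material
6 | (4R)-4-(6-methylhepta-1,5-dien-2-yl)oxan-2-one | O=C1C[C@H](C(=C)CCC=C(C)C)CCO1 | intermediate
7 | lithium enolate of 6 | [Li]OC1=C[C@H](C(=C)CCC=C(C)C)CCO1 | intermediate
8 | (3S,4R)-3-methyl-4-(6-methylhepta-1,5-dien-2-yl)oxan-2-one | O=C1[C@@H](C)[C@H](C(=C)CCC=C(C)C)CCO1 | intermediate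
9 | (3-bromoprop-1-yn-1-yl)trimethylsilane | C[Si](C)(C)C#CCBr | starting material
10 | lithium enolate of 8 | [Li]OC1=C(C)[C@H](C(=C)CCC=C(C)C)CCO1 | intermediate
11 | (3S,4S)-3-methyl-4-(6-methylhepta-1,5-dien-2-yl)-3-[3-(trimethylsilyl)prop-2-yn-1-yl]oxan-2-one | O=C1[C@@](C)(CC#C[Si](C)(C)C)[C@H](C(=C)CCC=C(C)C)CCO1 | intermediate
12 | potassium (2S,3S)-5-hydroxy-2-methyl-3-(6-methylhepta-1,5-dien-2-yl)-2-(prop-2-yn-1-yl)pentanoate | [K+].[O-]C(=O)[C@@](C)(CC#C)[C@H](C(=C)CCC=C(C)C)CCO | intermediate
13 | tert-butyldimethylsilyl (2S,3S)-5-[(tert-butyldimethylsilyl)oxy]-2-methyl-3-(6-methylhepta-1,5-dien-2-yl)-2-(prop-2-yn-1-yl)pentanoate | CC(C)(C)[Si](C)(C)OC(=O)[C@@](C)(CC#C)[C@H](C(=C)CCC=C(C)C)CCO[Si](C)(C)C(C)(C)C | intermediate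
14 | (2S,3S)-5-[(tert-butyldimethylsilyl)oxy]-2-methyl-3-(6-methylhepta-1,5-dien-2-yl)-2-(prop-2-yn-1-yl)pentanoic acid | OC(=O)[C@@](C)(CC#C)[C@H](C(=C)CCC=C(C)C)CCO[Si](C)(C)C(C)(C)C | intermediate
15 | 1,3-dioxoisoindolin-2-yl (2S,3S)-5-[(tert-butyldimethylsilyl)oxy]-2-methyl-3-(6-methylhepta-1,5-dien-2-yl)-2-(prop-2-yn-1-yl)pentanoate | O=C(ON1C(=O)c2ccccc2C1=O)[C@@](C)(CC#C)[C@H](C(=C)CCC=C(C)C)CCO[Si](C)(C)C(C)(C)C | intermediate
16 | 1,3-dioxoisoindolin-2-yl (2S,3S)-2-[2-(acetyloxy)prop-2-en-1-yl]-5-[(tert-butyldimethylsilyl)oxy]-2-methyl-3-(6-methylhepta-1,5-dien-2-yl)pentanoate | O=C(ON1C(=O)c2ccccc2C1=O)[C@@](C)(CC(=C)OC(C)=O)[C@H](C(=C)CCC=C(C)C)CCO[Si](C)(C)C(C)(C)C | intermediate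
17 | (2R,5S,9S,10S)-2β-acetoxy-12-[(tert-butyldimethylsilyl)oxy]-13,14,15,16-tetranorlabd-8(17)-ene (5α-H, 9α-H, 10β-CH3) | C=C1CC[C@H]2C(C)(C)C[C@@H](OC(C)=O)C[C@]2(C)[C@H]1CCO[Si](C)(C)C(C)(C)C | intermediate
18 | (2R,5S,9S,10S)-2β-acetoxy-13,14,15,16-tetranorlabd-8(17)-en-12-ol | C=C1CC[C@H]2C(C)(C)C[C@@H](OC(C)=O)C[C@]2(C)[C@H]1CCO | intermediate
19 | (2R,5S,9S,10S)-2β-acetoxy-12-iodo-13,14,15,16-tetranorlabd-8(17)-ene | C=C1CC[C@H]2C(C)(C)C[C@@H](OC(C)=O)C[C@]2(C)[C@H]1CCI | intermediate
20 | but-2-ynoic acid | CC#CC(=O)O | starting material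
21 | (2Z)-3-iodobut-2-enoic acid | C/C(I)=C/C(=O)O | intermediate
22 | 2-(trimethylsilyl)ethyl (2Z)-3-iodobut-2-enoate | C/C(I)=C/C(=O)OCC[Si](C)(C)C | intermediate
23 | [(2R,5S,9S,10S)-2β-acetoxy-13,14,15,16-tetranorlabd-8(17)-en-12-yl]zinc iodide | C=C1CC[C@H]2C(C)(C)C[C@@H](OC(C)=O)C[C@]2(C)[C@H]1CC[Zn]I | intermediate
24 | 2-(trimethylsilyl)ethyl (2R,5S,9S,10S)-2β-acetoxylabda-8(17),13Z-dien-15-oate | C=C1CC[C@H]2C(C)(C)C[C@@H](OC(C)=O)C[C@]2(C)[C@H]1CC/C(C)=C\C(=O)OCC[Si](C)(C)C | intermediate
25 | (2R,5S,9S,10S)-2β-acetoxylabda-8(17),13Z-dien-15-oic acid | C=C1CC[C@H]2C(C)(C)C[C@@H](OC(C)=O)C[C@]2(C)[C@H]1CC/C(C)=C\C(=O)O | target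

**Step count**

Total steps: 15. Longest linear sequence: 13 (steps 1 to 11, then 14 and 15); steps 12 and 13 make the side-chain partner.

**Steps most likely to fail**

1. Step 9 (proposed new method). What may go wrong: reduction or 1,5-hydrogen shift of the C10 or C4 radical before ring closure, or weak facial control at C10 or C2. The fallback uses known reaction types, sets out from 16 and comes back at 17. The C10 radical, generated as in step 9, is trapped by TEMPO to give the alkoxyamine F1 (C10 epimers). Zn/AcOH cleaves the N–O bond to give the tertiary alcohol F2. Ionisation with SnCl4 (CH2Cl2, −78 °C, 2,6-di-tert-butylpyridine) starts a cation–olefin bicyclisation through the same chair: the C10 cation is attacked by C5 of the isopropylidene group and the C4 cation is captured by the enol acetate acting as terminator, which gives after aqueous work-up the C2 ketone F3. NaBH4 (MeOH, 0 °C) should reduce F3 from the α face, anti to C19/C20, to the axial 2β-alcohol F4, and Ac2O/DMAP/pyridine returns 17.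

2. Step 8. What may go wrong: loss of the N-acyloxyphthalimide by acyl transfer under the carboxylate/carbonate conditions, or diversion of the 1,6-enyne at ruthenium. The fallback changes the order of events and the carboxyl protection, sets out from 14 and comes back at 16. The acid is first masked as the allyl ester F5 (allyl bromide, K2CO3, DMF); the Markovnikov addition of AcOH is run on this robust ester to give the enol acetate allyl ester F6; the allyl group is removed under neutral conditions (Pd(PPh3)4, PhSiH3, CH2Cl2) to give the enol acetate acid F7; esterification with N-hydroxyphthalimide as in step 7 then gives 16.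

3. Step 3. What may go wrong: protodeboronation of the α-branched alkenylboronic acid outrunning transmetalation, or low facial selectivity for an alkenyl group substituted at the metal-bearing carbon. The fallback replaces catalyst control by desymmetrisation, sets out from 2 (through 3) and 5, and comes back at 6. The lithium dialkenylcuprate made from 3 and CuI adds to 5 (Me3SiCl, THF, −78 °C) to give the racemic lactone F8. Saponification and oxidation of the primary alcohol (TEMPO, PhI(OAc)2, MeCN/H2O) turn the stereocentre into a prochiral one in the glutaric acid F9. Ac2O closes the achiral cyclic anhydride F10. Alkaloid-mediated methanolysis (quinidine or quinine, the pseudo-enantiomer being chosen to give the 3R compound) gives the half-ester F11. The free acid is reduced through its mixed anhydride (ClCO2Et, Et3N; then NaBH4) to the hydroxy ester F12, which lactonises with TsOH (cat.) to 6.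

Further compounds
F1 | step 9 | (5S)-7-[(tert-butyldimethylsilyl)oxy]-4-methyl-5-(6-methylhepta-1,5-dien-2-yl)-4-[(2,2,6,6-tetramethylpiperidin-1-yl)oxy]hept-1-en-2-yl acetate (C4 epimers) | CC(=O)OC(=C)CC(C)(ON1C(C)(C)CCCC1(C)C)[C@H](C(=C)CCC=C(C)C)CCO[Si](C)(C)C(C)(C)C
F2 | step 9 | (5S)-7-[(tert-butyldimethylsilyl)oxy]-4-hydroxy-4-methyl-5-(6-methylhepta-1,5-dien-2-yl)hept-1-en-2-yl acetate (C4 epimers) | CC(=O)OC(=C)CC(C)(O)[C@H](C(=C)CCC=C(C)C)CCO[Si](C)(C)C(C)(C)C
F3 | step 9 | (5S,9S,10S)-12-[(tert-butyldimethylsilyl)oxy]-13,14,15,16-tetranorlabd-8(17)-en-2-one | C=C1CC[C@H]2C(C)(C)CC(=O)C[C@]2(C)[C@H]1CCO[Si](C)(C)C(C)(C)C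
F4 | step 9 | (2R,5S,9S,10S)-12-[(tert-butyldimethylsilyl)oxy]-13,14,15,16-tetranorlabd-8(17)-en-2β-ol | C=C1CC[C@H]2C(C)(C)C[C@@H](O)C[C@]2(C)[C@H]1CCO[Si](C)(C)C(C)(C)C
F5 | step 8 | prop-2-en-1-yl (2S,3S)-5-[(tert-butyldimethylsilyl)oxy]-2-methyl-3-(6-methylhepta-1,5-dien-2-yl)-2-(prop-2-yn-1-yl)pentanoate | C=CCOC(=O)[C@@](C)(CC#C)[C@H](C(=C)CCC=C(C)C)CCO[Si](C)(C)C(C)(C)C
F6 | step 8 | prop-2-en-1-yl (2S,3S)-2-[2-(acetyloxy)prop-2-en-1-yl]-5-[(tert-butyldimethylsilyl)oxy]-2-methyl-3-(6-methylhepta-1,5-dien-2-yl)pentanoate | C=CCOC(=O)[C@@](C)(CC(=C)OC(C)=O)[C@H](C(=C)CCC=C(C)C)CCO[Si](C)(C)C(C)(C)C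
F7 | step 8 | (2S,3S)-2-[2-(acetyloxy)prop-2-en-1-yl]-5-[(tert-butyldimethylsilyl)oxy]-2-methyl-3-(6-methylhepta-1,5-dien-2-yl)pentanoic acid | OC(=O)[C@@](C)(CC(=C)OC(C)=O)[C@H](C(=C)CCC=C(C)C)CCO[Si](C)(C)C(C)(C)C
F8 | step 3 | rac-4-(6-methylhepta-1,5-dien-2-yl)oxan-2-one | O=C1CC(C(=C)CCC=C(C)C)CCO1
F9 | step 3 | 3-(6-methylhepta-1,5-dien-2-yl)pentanedioic acid | OC(=O)CC(C(=C)CCC=C(C)C)CC(=O)O
F10 | step 3 | 4-(6-methylhepta-1,5-dien-2-yl)oxane-2,6-dione | O=C1CC(C(=C)CCC=C(C)C)CC(=O)O1
F11 | step 3 | (3R)-5-methoxy-3-(6-methylhepta-1,5-dien-2-yl)-5-oxopentanoic acid | COC(=O)C[C@H](C(=C)CCC=C(C)C)CC(=O)O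
F12 | step 3 | methyl (3R)-5-hydroxy-3-(6-methylhepta-1,5-dien-2-yl)pentanoate | COC(=O)C[C@H](C(=C)CCC=C(C)C)CCO
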